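**Plan**

- Retrosynthesis: the C4–C4a aryl–acyl bond of the pyranone ring is cut last, then the O1–C2 tertiary aryl ether bond. C4 is the oxidised terminal vinyl carbon and the side-chain OH the hydrated prenyl end of a linalyl unit.
- Enabling feature: on the benzo ring, O1 (on C8a) and the C6 hydroxyl are para; C4a and C7 are para to each other and each is ortho to one of these oxygens. The arene is therefore twofold-symmetric 2,5-dibromohydroquinone: the bromine ortho to the ether oxygen becomes the aryl anion that closes the ring, the other stays as C7–Br.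
- Forward: geraniol → methyl carbonate → palladium-catalysed asymmetric O-allylation of the dibromohydroquinone → silyl protection → hydroboration of the vinyl group → hydration of the prenyl alkene → acid → N-methoxy-N-methylamide → desilylation → anionic closure of the pyranone ring, the only ring formed, which gives the target directly.
- Stereochemistry: the single stereocentre (C2, R) is set by the chiral ligand in the allylic etherification. Afterwards the C2–O1 bond sees no strong acid and no conditions for retro-oxa-Michael cleavage; the ring is closed at −78 °C.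
- An aryl anion is used instead of electrophilic acylation because C4a is meta to the C6 oxygen and para to bromine (poorly activated), the tertiary ether and tertiary alcohol are acid-labile, and late bromination of a 6-hydroxychromanone would compete at C5.

Key step: step 9

Assumption: with geranyl (E) methyl carbonate the (R,R)-ligand is taken to deliver the (R)-ether. Olefin geometry and ligand enantiomer together fix the sense, so the (S,S)-ligand is used instead if the sense proves opposite, with nothing else changed.

**Step 1**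
Reactants: 1 geraniol, (2E)-3,7-dimethylocta-2,6-dien-1-ol
Product: 2 geranyl methyl carbonate, methyl (2E)-3,7-dimethylocta-2,6-dien-1-yl carbonate
Conditions: ClCO2Me, pyridine, CH2Cl2, 0 °C
Reagents that add atoms: methyl chloroformate, COC(=O)Cl
Why: Acylation of the primary allylic alcohol installs the carbonate leaving group needed for neutral palladium ionisation and leaves the E alkene untouched.

**Step 2**
Reactants: 2 geranyl methyl carbonate; 3 2,5-dibromobenzene-1,4-diol (threefold excess)
Product: 4 2,5-dibromo-4-{[(3R)-3,7-dimethylocta-1,6-dien-3-yl]oxy}phenol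
Conditions: Pd2(dba)3·CHCl3 (2 mol%), (R,R)-DACH-phenyl Trost ligand (6 mol%), CH2Cl2/THF, 0 °C to rt
Reagents that add atoms: none
Why: Zerovalent palladium ionises the carbonate to a 1,1-disubstituted π-allyl complex, the released methoxide deprotonates 3, and the phenoxide attacks the more substituted allyl terminus inside the chiral pocket of the ligand (Trost asymmetric allylic alkylation of phenols, the known route from geranyl carbonate to linalyl aryl ethers), so the ligand sets the R configuration of the new tertiary ether carbon while the excess of the symmetric diol suppresses double allylation.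

**Step 3**
Reactants: 4 2,5-dibromo-4-{[(3R)-3,7-dimethylocta-1,6-dien-3-yl]oxy}phenol
Product: 5 {2,5-dibromo-4-{[(3R)-3,7-dimethylocta-1,6-dien-3-yl]oxy}phenoxy}tri(propan-2-yl)silane
Conditions: TIPSCl, imidazole, DMF, rt
Reagents that add atoms: triisopropylsilyl chloride, CC(C)[Si](Cl)(C(C)C)C(C)C
Why: Imidazole-promoted silylation masks the remaining phenol as a bulky silyl ether that should survive the oxidative and radical steps which a free, electron-rich bromophenol would not.

**Step 4**
Reactants: 5 {2,5-dibromo-4-{[(3R)-3,7-dimethylocta-1,6-dien-3-yl]oxy}phenoxy}tri(propan-2-yl)silane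
Product: 7 (3R)-3-{2,5-dibromo-4-[tri(propan-2-yl)silyloxy]phenoxy}-3,7-dimethyloct-6-en-1-ol, via alkylborane 6 (not isolated)
Conditions: 9-BBN (1.5 equiv), THF, 0 °C to rt; then NaBO3·4H2O, H2O, rt
Reagents that add atoms: 9-borabicyclo[3.3.1]nonane, B1C2CCCC1CCC2 (boron unit of 6); sodium perborate, [Na+].[O-]OB=O (hydroxyl oxygen of 7)
Why: Anti-Markovnikov hydroboration with 9-BBN takes the monosubstituted vinyl group in preference to the trisubstituted alkene and puts boron on the terminal carbon, and perborate then oxidises the C–B bond under mild conditions without involving the quaternary stereocentre.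

**Step 5**
Reactants: 7 (3R)-3-{2,5-dibromo-4-[tri(propan-2-yl)silyloxy]phenoxy}-3,7-dimethyloct-6-en-1-ol
Product: 8 (3R)-3-{2,5-dibromo-4-[tri(propan-2-yl)silyloxy]phenoxy}-3,7-dimethyloctane-1,7-diol
Conditions: Co(acac)2 (20 mol%), PhSiH3 (2.5 equiv), O2 (1 atm), THF, rt
Reagents that add atoms: dioxygen, O=O
Why: In the Mukaiyama hydration a cobalt hydride transfers a hydrogen atom to the trisubstituted alkene, and the tertiary radical is trapped by O2 and reduced to the Markovnikov tertiary alcohol, conditions to which aryl bromides, the silyl ether and the primary alcohol are inert.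

**Step 6**
Reactants: 8 (3R)-3-{2,5-dibromo-4-[tri(propan-2-yl)silyloxy]phenoxy}-3,7-dimethyloctane-1,7-diol
Product: 10 (3R)-3-{2,5-dibromo-4-[tri(propan-2-yl)silyloxy]phenoxy}-7-hydroxy-3,7-dimethyloctanoic acid, via aldehyde 9 (not isolated)
Conditions: TEMPO (20 mol%), PhI(OAc)2 (2.2 equiv), MeCN/H2O 1:1, rt
Reagents that add atoms: water, O
Why: Oxoammonium oxidation (TEMPO with PhI(OAc)2 in aqueous MeCN) takes the primary alcohol through the aldehyde hydrate to the acid, cannot oxidise the tertiary alcohol, and is close enough to neutral that the β-aryloxy carbonyl compounds should not eliminate.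

**Step 7**
Reactants: 10 (3R)-3-{2,5-dibromo-4-[tri(propan-2-yl)silyloxy]phenoxy}-7-hydroxy-3,7-dimethyloctanoic acid
Product: 12 (3R)-3-{2,5-dibromo-4-[tri(propan-2-yl)silyloxy]phenoxy}-7-hydroxy-N-methoxy-N,3,7-trimethyloctanamide, via acyl imidazolide 11 (not isolated)
Conditions: CDI (1.2 equiv), CH2Cl2, rt; then MeNH(OMe)·HCl (1.5 equiv), rt
Reagents that add atoms: 1,1'-carbonyldiimidazole, O=C(n1ccnc1)n1ccnc1 (imidazole unit of 11); N,O-dimethylhydroxylamine hydrochloride, CNOC.Cl
Why: Carbonyldiimidazole activation followed by aminolysis with N,O-dimethylhydroxylamine (Weinreb amide formation) needs no strong base, and the hindered tertiary alcohol does not compete.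

**Step 8**
Reactants: 12 (3R)-3-{2,5-dibromo-4-[tri(propan-2-yl)silyloxy]phenoxy}-7-hydroxy-N-methoxy-N,3,7-trimethyloctanamide
Product: 13 (3R)-3-(2,5-dibromo-4-hydroxyphenoxy)-7-hydroxy-N-methoxy-N,3,7-trimethyloctanamide
Conditions: TBAF (1.1 equiv), AcOH (1.1 equiv), THF, 0 °C
Reagents that add atoms: none
Why: Fluoride cleaves the aryl Si–O bond (silyl ether deprotection), and the acetic acid buffer keeps the medium from becoming basic enough for β-elimination of the aryloxide.

**Step 9**
Reactants: 13 (3R)-3-(2,5-dibromo-4-hydroxyphenoxy)-7-hydroxy-N-methoxy-N,3,7-trimethyloctanamide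
Product: 16 (2R)-7-bromo-6-hydroxy-2-(4-hydroxy-4-methylpentyl)-2-methyl-2,3-dihydro-4H-chromen-4-one (target), via aryllithium 14 (not isolated), via lithium hemiaminalate 15 (not isolated)
Conditions: t-BuLi (4.2 equiv, slow addition), THF, −78 °C; then sat. aq NH4Cl
Reagents that add atoms: none
Why: After deprotonation of the phenol and the tertiary alcohol, bromine–lithium exchange should take place at the bromine ortho to the ether oxygen, because the other bromine sits ortho to a lithium phenoxide on an electron-rich position that exchanges far more slowly at −78 °C; the aryllithium then adds to the tethered N-methoxy-N-methylamide to give a chelated lithium hemiaminalate that releases the ketone only on quench, so over-addition is excluded. The closest known reaction type is the Parham cyclisation (cycliacylation) of ortho-bromoaryl-tethered Weinreb amides to benzo-fused cyclic ketones. The pyranone ring closes in a 6-exo-trig mode, the aryl carbanion attacking the amide carbonyl whose C=O bond is exocyclic to the new ring. No stereocentre is formed and C2 is carried through unchanged, since the conditions are non-acidic and the only leaving group available for a retro-oxa-Michael reaction would be a hydroquinone dianion. The step needs site selectivity between the two C–Br bonds and chemoselectivity of exchange over attack on the amide; the phenoxide, the six-membered transition state open only to the proximal aryllithium, and the bulk and speed of t-BuLi should secure both.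

**Compound list**

1 | geraniol, (2E)-3,7-dimethylocta-2,6-dien-1-ol | CC(C)=CCC/C(C)=C/CO | starting material
2 | geranyl methyl carbonate | CC(C)=CCC/C(C)=C/COC(=O)OC | intermediate
3 | 2,5-dibromobenzene-1,4-diol | Oc1cc(Br)c(O)cc1Br | starting material
4 | 2,5-dibromo-4-{[(3R)-3,7-dimethylocta-1,6-dien-3-yl]oxy}phenol | C=C[C@@](C)(CCC=C(C)C)Oc1cc(Br)c(O)cc1Br | intermediate
5 | {2,5-dibromo-4-{[(3R)-3,7-dimethylocta-1,6-dien-3-yl]oxy}phenoxy}tri(propan-2-yl)silane | C=C[C@@](C)(CCC=C(C)C)Oc1cc(Br)c(O[Si](C(C)C)(C(C)C)C(C)C)cc1Br | intermediate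
6 | 9-alkyl-9-borabicyclo[3.3.1]nonane from 5, boron on the former terminal vinyl carbon, stereocentre unchanged (not isolated) | B1(CC[C@@](C)(CCC=C(C)C)Oc3cc(Br)c(O[Si](C(C)C)(C(C)C)C(C)C)cc3Br)C2CCCC1CCC2 | intermediate
7 | (3R)-3-{2,5-dibromo-4-[tri(propan-2-yl)silyloxy]phenoxy}-3,7-dimethyloct-6-en-1-ol | OCC[C@@](C)(CCC=C(C)C)Oc1cc(Br)c(O[Si](C(C)C)(C(C)C)C(C)C)cc1Br | intermediate
8 | (3R)-3-{2,5-dibromo-4-[tri(propan-2-yl)silyloxy]phenoxy}-3,7-dimethyloctane-1,7-diol | OCC[C@@](C)(CCCC(C)(C)O)Oc1cc(Br)c(O[Si](C(C)C)(C(C)C)C(C)C)cc1Br | intermediate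
9 | (3R)-3-{2,5-dibromo-4-[tri(propan-2-yl)silyloxy]phenoxy}-7-hydroxy-3,7-dimethyloctanal (not isolated) | O=CC[C@@](C)(CCCC(C)(C)O)Oc1cc(Br)c(O[Si](C(C)C)(C(C)C)C(C)C)cc1Br | intermediate
10 | (3R)-3-{2,5-dibromo-4-[tri(propan-2-yl)silyloxy]phenoxy}-7-hydroxy-3,7-dimethyloctanoic acid | OC(=O)C[C@@](C)(CCCC(C)(C)O)Oc1cc(Br)c(O[Si](C(C)C)(C(C)C)C(C)C)cc1Br | intermediate
11 | N-acylimidazole of acid 10 (not isolated) | O=C(C[C@@](C)(CCCC(C)(C)O)Oc1cc(Br)c(O[Si](C(C)C)(C(C)C)C(C)C)cc1Br)n1ccnc1 | intermediate
12 | (3R)-3-{2,5-dibromo-4-[tri(propan-2-yl)silyloxy]phenoxy}-7-hydroxy-N-methoxy-N,3,7-trimethyloctanamide | CON(C)C(=O)C[C@@](C)(CCCC(C)(C)O)Oc1cc(Br)c(O[Si](C(C)C)(C(C)C)C(C)C)cc1Br | intermediate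
13 | (3R)-3-(2,5-dibromo-4-hydroxyphenoxy)-7-hydroxy-N-methoxy-N,3,7-trimethyloctanamide | CON(C)C(=O)C[C@@](C)(CCCC(C)(C)O)Oc1cc(Br)c(O)cc1Br | intermediate
14 | trilithiated 13: lithium phenoxide, lithium tertiary alkoxide, aryllithium ortho to the ether oxygen (not isolated) | CON(C)C(=O)C[C@@](C)(CCCC(C)(C)O[Li])Oc1cc(Br)c(O[Li])cc1[Li] | intermediate
15 | trilithium hemiaminalate, (2R)-chroman with C4 bearing OLi and N(OMe)Me, either configuration at C4 (not isolated) | [Li]OC(C)(C)CCC[C@]1(C)CC(O[Li])(N(C)OC)c2cc(O[Li])c(Br)cc2O1 | intermediate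
16 | (2R)-7-bromo-6-hydroxy-2-(4-hydroxy-4-methylpentyl)-2-methyl-2,3-dihydro-4H-chromen-4-one | CC(C)(O)CCC[C@]1(C)CC(=O)c2cc(O)c(Br)cc2O1 | target

**Totals**

Total step count: 9. Longest linear sequence: 9 steps (1 → 16).

**Steps most likely to fail**

Step 2. The product ether carries an acidic, hindered bromophenoxide as a leaving group, so zerovalent palladium may re-ionise it; this would erode the branched selectivity and the ee. Double allylation and an unexpected facial sense are further risks. Fallback: the stereocentre is taken from the chiral pool instead of from catalysis. This fallback sets out from no numbered compound; it replaces 1–3 with commercial (R)-(−)-linalool F1 and 1,4-dibromo-2-fluoro-5-nitrobenzene F2. The potassium alkoxide of F1 (KN(SiMe3)2, THF, −20 °C) should displace the fluoride para to the nitro group by SNAr without touching the C–O bond of linalool, giving nitro ether F3 with retained configuration. Fe/NH4Cl in aqueous EtOH should reduce F3 to aniline F4. Sandmeyer-type borylation (t-BuONO, B2pin2, MeCN, rt) should give pinacol boronate F5, and NaBO3·4H2O in THF/H2O should oxidise it to phenol 4, where the route is rejoined.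

Step 9. Exchange may occur at the bromine ortho to the phenoxide, the aryllithium may be protonated by incompletely deprotonated hydroxyls, or the alkyllithium may attack the amide. Fallback: the same C4–C4a bond is made by palladium catalysis at the alkane oxidation level, then C4 is oxidised. It sets out from compound 5 through its borane 6. Instead of oxidising 6, PdCl2(dppf) and aqueous K3PO4 are added (DMF/THF, 50 °C, high dilution); only the palladium inserted ortho to the ether oxygen can reach the tethered borane, so an intramolecular B-alkyl Suzuki–Miyaura coupling should give (2R)-chroman F6. Mukaiyama hydration as in step 5 should give tertiary alcohol F7. Benzylic oxidation at C4 (Rh2(cap)4, t-BuOOH, CH2Cl2) should give silyl-protected chromanone F8, and TBAF/AcOH should then give compound 16.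

Step 5. The radical hydration may stall at the hydroperoxide or over-reduce the alkene to the alkane. Fallback: ionic Markovnikov hydration. It sets out from compound 7: Hg(OAc)2 in THF/H2O should give organomercurial F9, and NaBH4 in aqueous NaOH should demercurate it to compound 8, where the route is rejoined.

**Further compounds**

F1 | step 2 | (R)-(−)-linalool, (3R)-3,7-dimethylocta-1,6-dien-3-ol (bought) | C=C[C@@](C)(CCC=C(C)C)O
F2 | step 2 | 1,4-dibromo-2-fluoro-5-nitrobenzene (bought) | [O-][N+](=O)c1cc(Br)c(F)cc1Br
F3 | step 2 | 1,4-dibromo-2-{[(3R)-3,7-dimethylocta-1,6-dien-3-yl]oxy}-5-nitrobenzene | C=C[C@@](C)(CCC=C(C)C)Oc1cc(Br)c([N+](=O)[O-])cc1Br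
F4 | step 2 | 2,5-dibromo-4-{[(3R)-3,7-dimethylocta-1,6-dien-3-yl]oxy}aniline | C=C[C@@](C)(CCC=C(C)C)Oc1cc(Br)c(N)cc1Br
F5 | step 2 | 2-(2,5-dibromo-4-{[(3R)-3,7-dimethylocta-1,6-dien-3-yl]oxy}phenyl)-4,4,5,5-tetramethyl-1,3,2-dioxaborolane | C=C[C@@](C)(CCC=C(C)C)Oc1cc(Br)c(B2OC(C)(C)C(C)(C)O2)cc1Br
F6 | step 9 | {[(2R)-7-bromo-2-methyl-2-(4-methylpent-3-en-1-yl)-3,4-dihydro-2H-chromen-6-yl]oxy}tri(propan-2-yl)silane | CC(C)=CCC[C@]1(C)CCc2cc(O[Si](C(C)C)(C(C)C)C(C)C)c(Br)cc2O1
F7 | step 9 | 5-{(2R)-7-bromo-2-methyl-6-[tri(propan-2-yl)silyloxy]-3,4-dihydro-2H-chromen-2-yl}-2-methylpentan-2-ol | CC(C)(O)CCC[C@]1(C)CCc2cc(O[Si](C(C)C)(C(C)C)C(C)C)c(Br)cc2O1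
F8 | step 9 | (2R)-7-bromo-2-(4-hydroxy-4-methylpentyl)-2-methyl-6-[tri(propan-2-yl)silyloxy]-2,3-dihydro-4H-chromen-4-one | CC(C)(O)CCC[C@]1(C)CC(=O)c2cc(O[Si](C(C)C)(C(C)C)C(C)C)c(Br)cc2O1
F9 | step 5 | acetoxymercurio adduct of 7: C6 bears HgOAc (either configuration), C7 bears OH | OCC[C@@](C)(CCC([Hg]OC(C)=O)C(C)(C)O)Oc1cc(Br)c(O[Si](C(C)C)(C(C)C)C(C)C)cc1Br
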